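**Plan**

1. The target is read as methyl (2E,6E)-nona-2,6-dienoate (C1–C9) with the (S)-5-acetoxy-4-methylpentyl chain on C2, a methyl on C6 and a furan-3-yl ring on C9. The enabling feature is the acyclic 1,5-diene C2=C3–C4–C5–C6=C7: C4 is the γ-carbon of the C1–C3 enoate and C5 is the allylic CH2 of the C6=C7 alkene, so an oxygen bridge C3–O–C7 turns C4=C3–O–C7–C6=C5 into an allyl vinyl ether. The furan ring is a spectator.
2. Retrosynthesis: OAc ⇒ OTBS; C3–H ⇒ C3–OTf ⇒ C3=O (β-keto ester 23); C4–C5 is cut by a retro-[3,3] shift into allenoate 12 (C1–C4 plus side chain) and racemic carbinol 19 (C5–C9 plus furan). Then 12 ⇒ ylide 9 + ketene (C2=C3), 9 ⇒ iodide 6 (C2–C1′), 6 ⇒ bromide 2 + ethylene oxide; 19 ⇒ aldehyde 17 + isopropenyl Grignard (C6–C7), 17 ⇒ 3-bromofuran + oxetane.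
3. Forward: the allenoate arm (steps 1–5) and the furan arm (steps 6–8) are built separately and joined at C4–C5 in step 9. Steps 10–11 lower C3 from ketone to alkene CH, and steps 12–13 exchange TBS for acetate.
4. Stereochemistry: the (S)-centre is bought as (R)-3-bromo-2-methylpropan-1-ol and is never at a reacting or acidic carbon (the descriptor changes only through CIP priorities). 6E comes from the chair transition state of step 9. 2E comes from the chelation-controlled Z-enol triflate (step 10), reduced with retention (step 11).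

Key step: step 9

Remark: 19 is used as the racemate and 23 as a mixture of C2 epimers, because both centres are erased (steps 9 and 10). TBS = tert-butyldimethylsilyl, Tf = trifluoromethanesulfonyl; C1–C9 refer to the nonadienoate chain of the target.

Step 1
Reactants: 1 (2R)-3-bromo-2-methylpropan-1-ol
Product: 2 [(2R)-3-bromo-2-methylpropoxy](tert-butyl)dimethylsilane
Conditions: TBSCl, imidazole, CH2Cl2, 0 → 23 °C
Reagents that add atoms: tert-butyldimethylsilyl chloride, CC(C)(C)[Si](C)(C)Cl
Why: Imidazole-assisted silylation of the primary alcohol masks the hydroxyl for the organometallic and basic steps that follow and leaves the stereocentre untouched.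

Step 2
Reactants: 2 [(2R)-3-bromo-2-methylpropoxy](tert-butyl)dimethylsilane; 3 ethylene oxide
Product: 5 (4S)-5-(TBSO)-4-methylpentan-1-ol, via Grignard reagent 4 (not isolated)
Conditions: Mg, THF, 50 °C; then CuI (10 mol %), 3, −30 → 0 °C
Reagents that add atoms: none
Why: The primary Grignard reagent 4 opens ethylene oxide under copper(I) catalysis (epoxide alkylation) and so adds the two missing CH2 groups, while the methyl-bearing centre is neither acidic nor at the reacting carbon and keeps its configuration (R becomes S only because the CIP priorities change).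

Step 3
Reactants: 5 (4S)-5-(TBSO)-4-methylpentan-1-ol
Product: 6 tert-butyl{[(2S)-5-iodo-2-methylpentyl]oxy}dimethylsilane
Conditions: I2, PPh3, imidazole, CH2Cl2, 0 → 23 °C
Reagents that add atoms: iodine, II
Why: Iodination of a primary alcohol with PPh3/I2/imidazole (Appel-type reaction) proceeds by SN2 at the CH2OH carbon under buffered conditions that a primary TBS ether tolerates.

Step 4
Reactants: 6 tert-butyl{[(2S)-5-iodo-2-methylpentyl]oxy}dimethylsilane; 7 methyl (triphenyl-λ5-phosphanylidene)acetate
Product: 9 methyl (6S)-7-(TBSO)-6-methyl-2-(triphenyl-λ5-phosphanylidene)heptanoate, via phosphonium iodide 8 (not isolated)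
Conditions: 7 (2.1 equiv), EtOAc, reflux; filtration
Reagents that add atoms: none
Why: C-Alkylation of the stabilised ylide by the primary iodide gives phosphonium salt 8, which a second equivalent of 7 deprotonates (transylidation) as the unsubstituted phosphonium iodide precipitates from ethyl acetate.

Step 5
Reactants: 9 methyl (6S)-7-(TBSO)-6-methyl-2-(triphenyl-λ5-phosphanylidene)heptanoate; 10 acetyl chloride
Product: 12 methyl 2-[(4S)-5-(TBSO)-4-methylpentyl]buta-2,3-dienoate, via ketene 11 (not isolated)
Conditions: Et3N, then 10 added slowly, CH2Cl2, 0 → 23 °C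
Reagents that add atoms: none
Why: Wittig olefination of ketene 11, generated in the flask from acetyl chloride and triethylamine, by the α-substituted stabilised ylide is the standard entry to 2-substituted buta-2,3-dienoates and installs C3 and C4 at the allene oxidation level.

Step 6
Reactants: 13 3-bromofuran; 14 oxetane
Product: 16 3-(furan-3-yl)propan-1-ol, via furan-3-yllithium 15 (not isolated)
Conditions: n-BuLi, THF, −78 °C; BF3·OEt2, then 14, −78 °C
Reagents that add atoms: none
Why: Bromine–lithium exchange at −78 °C gives furan-3-yllithium without isomerisation to the 2-lithio species, and this aryllithium opens BF3-activated oxetane (Lewis-acid-promoted cyclic ether opening) to attach the three-carbon chain at the furan 3-position.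

Step 7
Reactants: 16 3-(furan-3-yl)propan-1-ol
Product: 17 3-(furan-3-yl)propanal
Conditions: Dess–Martin periodinane, NaHCO3, CH2Cl2, 0 → 23 °C
Reagents that add atoms: none
Why: Buffered Dess–Martin oxidation converts the primary alcohol into the aldehyde without acid that could harm the furan.

Step 8
Reactants: 17 3-(furan-3-yl)propanal; 18 isopropenylmagnesium bromide
Product: 19 rac-1-(furan-3-yl)-4-methylpent-4-en-3-ol
Conditions: THF, −78 → 0 °C
Reagents that add atoms: none
Why: Grignard 1,2-addition to the aldehyde gives the 2-methylallylic alcohol as a racemate, which is sufficient because this carbinol centre is destroyed in step 9.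

Step 9
Reactants: 19 rac-1-(furan-3-yl)-4-methylpent-4-en-3-ol; 12 methyl 2-[(4S)-5-(TBSO)-4-methylpentyl]buta-2,3-dienoate
Product: 23 methyl (6E)-2-[(4S)-5-(TBSO)-4-methylpentyl]-9-(furan-3-yl)-6-methyl-3-oxonon-6-enoate, via potassium alkoxide 20 (not isolated), via dienolate adduct 21 (not isolated), via potassium enolate 22 (not isolated)
Conditions: 19 (1.1 equiv), KH (1.05 equiv), THF, 0 °C; then 12, −78 °C; DMPU, −78 → 23 °C
Reagents that add atoms: none
Why: Proposed new method: the potassium alkoxide 20 should add to the central allene carbon C3 of 12 (oxa-Michael addition) to give the ester enolate 21, in which C4=C3–O–C7–C6=C5 is an allyl vinyl ether carrying a carbanionic donor on C3, and an anion-accelerated [3,3] shift through a chair transition state should then form the C4–C5 σ bond while the O–C7 bond breaks, delivering the chelated β-keto ester enolate 22. The closest known reaction type is the carbanion-accelerated Claisen rearrangement of sulfonyl- and phosphoryl-stabilised 2-(allyloxy)allyl anions made by alkoxide addition to sulfonylallenes, together with the ester-enolate (Ireland) Claisen rearrangement; an ester-stabilised anion made from an allenoate has not been shown, hence the label. No ring is closed, since the six-membered array exists only in the transition state. No stereocentre of the target is formed: the carbinol centre of racemic 19 is destroyed so that both enantiomers converge on one alkene, C2 of 23 is a labile epimeric centre erased in step 10, and the remote (S)-centre is a spectator. The step needs E geometry at C6=C7, secured by the chair in which the 2-(furan-3-yl)ethyl group on C7 is equatorial because the axial position would clash 1,3-diaxially with the enolate substituent on C3, and it needs bond formation at the terminal C4 instead of C2, secured because C2 is fully substituted and only reaction through C4 leads to the stabilised 1,3-dicarbonyl enolate. Adding 12 to a slight excess of 20 at −78 °C before warming should keep free allenoate away from enolates 21 and 22 and so suppress Michael oligomerisation.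

Step 10
Reactants: 23 methyl (6E)-2-[(4S)-5-(TBSO)-4-methylpentyl]-9-(furan-3-yl)-6-methyl-3-oxonon-6-enoate
Product: 25 methyl (2Z,6E)-2-[(4S)-5-(TBSO)-4-methylpentyl]-9-(furan-3-yl)-6-methyl-3-(triflyloxy)nona-2,6-dienoate, via sodium enolate 24 (not isolated)
Conditions: NaH, THF, 0 °C; PhNTf2, 0 → 23 °C
Reagents that add atoms: N-phenylbis(trifluoromethanesulfonimide), O=S(=O)(N(c1ccccc1)S(=O)(=O)C(F)(F)F)C(F)(F)F
Why: O-Sulfonylation of the chelated (U-shaped) sodium enolate of the β-keto ester with the mild triflyl donor PhNTf2 should give the Z-enol triflate (OTf cis to CO2Me), erasing the epimeric C2 centre and fixing the geometry that becomes 2E under conditions that spare the furan and the silyl ether.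

Step 11
Reactants: 25 methyl (2Z,6E)-2-[(4S)-5-(TBSO)-4-methylpentyl]-9-(furan-3-yl)-6-methyl-3-(triflyloxy)nona-2,6-dienoate
Product: 26 methyl (2E,6E)-2-[(4S)-5-(TBSO)-4-methylpentyl]-9-(furan-3-yl)-6-methylnona-2,6-dienoate
Conditions: Pd(OAc)2 (5 mol %), PPh3 (10 mol %), HCO2H, Bu3N, DMF, 60 °C
Reagents that add atoms: none
Why: Palladium-catalysed formate reduction of the enol triflate (oxidative addition, formate decarboxylation to Pd–H, reductive elimination) replaces OTf by H with retention of the double-bond geometry, so the Z-triflate should give the 2E-enoate.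

Step 12
Reactants: 26 methyl (2E,6E)-2-[(4S)-5-(TBSO)-4-methylpentyl]-9-(furan-3-yl)-6-methylnona-2,6-dienoate
Product: 27 methyl (2E,6E)-9-(furan-3-yl)-2-[(4S)-5-hydroxy-4-methylpentyl]-6-methylnona-2,6-dienoate
Conditions: TBAF, AcOH, THF, 0 → 23 °C
Reagents that add atoms: none
Why: Fluoride cleavage of the primary TBS ether, buffered with acetic acid, frees the alcohol without base-induced isomerisation of the enoate or acid damage to the furan.

Step 13
Reactants: 27 methyl (2E,6E)-9-(furan-3-yl)-2-[(4S)-5-hydroxy-4-methylpentyl]-6-methylnona-2,6-dienoate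
Product: 28 methyl (2E,6E)-2-[(4S)-5-(acetyloxy)-4-methylpentyl]-9-(furan-3-yl)-6-methylnona-2,6-dienoate
Conditions: Ac2O, pyridine, DMAP (5 mol %), CH2Cl2, 23 °C
Reagents that add atoms: acetic anhydride, CC(=O)OC(C)=O
Why: DMAP-catalysed acetylation of the primary alcohol with acetic anhydride gives the acetate and completes the target without touching the methyl ester, the alkenes or the stereocentre.

**Compound list**

1 | (2R)-3-bromo-2-methylpropan-1-ol | BrC[C@H](C)CO | starting material
2 | [(2R)-3-bromo-2-methylpropoxy](tert-butyl)dimethylsilane | BrC[C@H](C)CO[Si](C)(C)C(C)(C)C | intermediate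
3 | ethylene oxide (oxirane) | C1CO1 | starting material
4 | bromido[(2R)-3-(TBSO)-2-methylpropyl]magnesium (Grignard reagent, not isolated) | Br[Mg]C[C@H](C)CO[Si](C)(C)C(C)(C)C | intermediate
5 | (4S)-5-{[tert-butyl(dimethyl)silyl]oxy}-4-methylpentan-1-ol | OCCC[C@H](C)CO[Si](C)(C)C(C)(C)C | intermediate
6 | tert-butyl{[(2S)-5-iodo-2-methylpentyl]oxy}dimethylsilane | ICCC[C@H](C)CO[Si](C)(C)C(C)(C)C | intermediate
7 | methyl (triphenyl-λ5-phosphanylidene)acetate | COC(=O)C=P(c1ccccc1)(c1ccccc1)c1ccccc1 | starting material
8 | [(6S)-7-(TBSO)-1-methoxy-6-methyl-1-oxoheptan-2-yl](triphenyl)phosphonium iodide (not isolated) | COC(=O)C(CCC[C@H](C)CO[Si](C)(C)C(C)(C)C)[P+](c1ccccc1)(c1ccccc1)c1ccccc1.[I-] | intermediate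
9 | methyl (6S)-7-{[tert-butyl(dimethyl)silyl]oxy}-6-methyl-2-(triphenyl-λ5-phosphanylidene)heptanoate | COC(=O)C(CCC[C@H](C)CO[Si](C)(C)C(C)(C)C)=P(c1ccccc1)(c1ccccc1)c1ccccc1 | intermediate
10 | acetyl chloride | CC(=O)Cl | starting material
11 | ketene (ethenone, not isolated) | C=C=O | intermediate
12 | methyl 2-[(4S)-5-{[tert-butyl(dimethyl)silyl]oxy}-4-methylpentyl]buta-2,3-dienoate | COC(=O)C(CCC[C@H](C)CO[Si](C)(C)C(C)(C)C)=C=C | intermediate
13 | 3-bromofuran | Brc1ccoc1 | starting material
14 | oxetane | C1COC1 | starting material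
15 | furan-3-yllithium (not isolated) | [Li]c1ccoc1 | intermediate
16 | 3-(furan-3-yl)propan-1-ol | OCCCc1ccoc1 | intermediate
17 | 3-(furan-3-yl)propanal | O=CCCc1ccoc1 | intermediate
18 | isopropenylmagnesium bromide | CC(=C)[Mg]Br | starting material
19 | rac-1-(furan-3-yl)-4-methylpent-4-en-3-ol | CC(=C)C(O)CCc1ccoc1 | intermediate
20 | potassium 1-(furan-3-yl)-4-methylpent-4-en-3-olate (not isolated) | CC(=C)C([O-])CCc1ccoc1.[K+] | intermediate
21 | potassium ester enolate of methyl 3-{[1-(furan-3-yl)-4-methylpent-4-en-3-yl]oxy}-2-[(4S)-5-(TBSO)-4-methylpentyl]but-3-enoate (2-alkoxy-1,3-dienolate, not isolated) | COC([O-])=C(CCC[C@H](C)CO[Si](C)(C)C(C)(C)C)C(=C)OC(CCc1ccoc1)C(C)=C.[K+] | intermediate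
22 | potassium C2=C3 enolate of 23 (not isolated) | COC(=O)C(CCC[C@H](C)CO[Si](C)(C)C(C)(C)C)=C([O-])CC/C(C)=C/CCc1ccoc1.[K+] | intermediate
23 | methyl (6E)-2-[(4S)-5-{[tert-butyl(dimethyl)silyl]oxy}-4-methylpentyl]-9-(furan-3-yl)-6-methyl-3-oxonon-6-enoate (C2 epimers) | COC(=O)C(CCC[C@H](C)CO[Si](C)(C)C(C)(C)C)C(=O)CC/C(C)=C/CCc1ccoc1 | intermediate
24 | sodium C2=C3 enolate of 23 (not isolated) | COC(=O)C(CCC[C@H](C)CO[Si](C)(C)C(C)(C)C)=C([O-])CC/C(C)=C/CCc1ccoc1.[Na+] | intermediate
25 | methyl (2Z,6E)-2-[(4S)-5-{[tert-butyl(dimethyl)silyl]oxy}-4-methylpentyl]-9-(furan-3-yl)-6-methyl-3-{[(trifluoromethyl)sulfonyl]oxy}nona-2,6-dienoate | COC(=O)/C(CCC[C@H](C)CO[Si](C)(C)C(C)(C)C)=C(\OS(=O)(=O)C(F)(F)F)CC/C(C)=C/CCc1ccoc1 | intermediate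
26 | methyl (2E,6E)-2-[(4S)-5-{[tert-butyl(dimethyl)silyl]oxy}-4-methylpentyl]-9-(furan-3-yl)-6-methylnona-2,6-dienoate | COC(=O)/C(=C/CC/C(C)=C/CCc1ccoc1)CCC[C@H](C)CO[Si](C)(C)C(C)(C)C | intermediate
27 | methyl (2E,6E)-9-(furan-3-yl)-2-[(4S)-5-hydroxy-4-methylpentyl]-6-methylnona-2,6-dienoate | COC(=O)/C(=C/CC/C(C)=C/CCc1ccoc1)CCC[C@H](C)CO | intermediate
28 | methyl (2E,6E)-2-[(4S)-5-(acetyloxy)-4-methylpentyl]-9-(furan-3-yl)-6-methylnona-2,6-dienoate | COC(=O)/C(=C/CC/C(C)=C/CCc1ccoc1)CCC[C@H](C)COC(C)=O | target

**Step count and risks**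

Total step count: 13. Longest linear sequence: 10 steps (steps 1–5, then 9–13).

The three steps most likely to fail:

1. Step 9 (proposed new method). The anionic [3,3] shift of the ester-stabilised anion may be outrun by retro-addition and anionic oligomerisation of the allenoate. Proton transfer may also move the vinyl ether into conjugation, after which a Claisen shift would allylate C2 instead of C4. The fallback is known chemistry, the γ-alkylation of a β-keto ester dianion; it sets out from 6 and 17 and comes back at 23. Iodide 6 should alkylate methyl acetoacetate (K2CO3, acetone, reflux) to give methyl 2-[(4S)-5-(TBSO)-4-methylpentyl]-3-oxobutanoate F1. Aldehyde 17 and ethyl 2-(triphenyl-λ5-phosphanylidene)propanoate (CH2Cl2, 23 °C) should give ethyl (2E)-5-(furan-3-yl)-2-methylpent-2-enoate F2. DIBAL-H (CH2Cl2, −78 °C) should reduce it to (2E)-5-(furan-3-yl)-2-methylpent-2-en-1-ol F3, and CBr4/PPh3 should convert this into 3-[(3E)-5-bromo-4-methylpent-3-en-1-yl]furan F4. The dianion of F1 (NaH, then n-BuLi, THF, 0 °C) should be alkylated by F4 at its terminal carbon C4, without allylic transposition and with retention of the E geometry, to give 23.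

2. Step 10. Chelation control may be incomplete, giving a mixture of triflate geometries, and base may eliminate triflate towards an allenoate; either would erode the 2E geometry after step 11. The fallback sets out from 23 and comes back at 26, bypassing 25 and step 11. NaBH4 (MeOH, 0 °C) should reduce the ketone to methyl (6E)-2-[(4S)-5-(TBSO)-4-methylpentyl]-9-(furan-3-yl)-3-hydroxy-6-methylnon-6-enoate F5 as a diastereomer mixture. MsCl/Et3N should give methyl (6E)-2-[(4S)-5-(TBSO)-4-methylpentyl]-9-(furan-3-yl)-6-methyl-3-[(methylsulfonyl)oxy]non-6-enoate F6. DBU (CH2Cl2, 23 °C) should then eliminate by the E1cB path through the ester enolate, which funnels all diastereomers into the more stable 2E-enoate 26.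

3. Step 4. C-Alkylation of the stabilised ylide by an unactivated primary iodide may be slow, with competing O-alkylation and incomplete transylidation. The fallback sets out from 6 and comes back at 12, bypassing 9 and step 5. Dilithiated propargyl alcohol (n-BuLi, 2 equiv, THF–DMPU) should be alkylated by 6 to give (7S)-8-(TBSO)-7-methyloct-2-yn-1-ol F7. Methyl chloroformate/pyridine should give (7S)-8-(TBSO)-7-methyloct-2-yn-1-yl methyl carbonate F8. Palladium-catalysed decarboxylative methoxycarbonylation (Pd(OAc)2, PPh3, CO, MeOH, 50 °C) through an allenylpalladium intermediate should then give allenoate 12.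

Further compounds
F1 | step 9 | methyl 2-[(4S)-5-{[tert-butyl(dimethyl)silyl]oxy}-4-methylpentyl]-3-oxobutanoate | COC(=O)C(CCC[C@H](C)CO[Si](C)(C)C(C)(C)C)C(C)=O
F2 | step 9 | ethyl (2E)-5-(furan-3-yl)-2-methylpent-2-enoate | CCOC(=O)/C(C)=C/CCc1ccoc1
F3 | step 9 | (2E)-5-(furan-3-yl)-2-methylpent-2-en-1-ol | OC/C(C)=C/CCc1ccoc1
F4 | step 9 | 3-[(3E)-5-bromo-4-methylpent-3-en-1-yl]furan | BrC/C(C)=C/CCc1ccoc1
F5 | step 10 | methyl (6E)-2-[(4S)-5-{[tert-butyl(dimethyl)silyl]oxy}-4-methylpentyl]-9-(furan-3-yl)-3-hydroxy-6-methylnon-6-enoate | COC(=O)C(CCC[C@H](C)CO[Si](C)(C)C(C)(C)C)C(O)CC/C(C)=C/CCc1ccoc1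
F6 | step 10 | methyl (6E)-2-[(4S)-5-{[tert-butyl(dimethyl)silyl]oxy}-4-methylpentyl]-9-(furan-3-yl)-6-methyl-3-[(methylsulfonyl)oxy]non-6-enoate | COC(=O)C(CCC[C@H](C)CO[Si](C)(C)C(C)(C)C)C(OS(C)(=O)=O)CC/C(C)=C/CCc1ccoc1
F7 | step 4 | (7S)-8-{[tert-butyl(dimethyl)silyl]oxy}-7-methyloct-2-yn-1-ol | OCC#CCCC[C@H](C)CO[Si](C)(C)C(C)(C)C
F8 | step 4 | (7S)-8-{[tert-butyl(dimethyl)silyl]oxy}-7-methyloct-2-yn-1-yl methyl carbonate | COC(=O)OCC#CCCC[C@H](C)CO[Si](C)(C)C(C)(C)C
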